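**Retrosynthetic overview**
- The only ring is closed last: ring-closing metathesis forms C2=C3 of a cyclohexenol, which is then oxidised to the enone and desilylated.
- The metathesis diene comes from a Nozaki–Hiyama–Kishi coupling (C1–C2) of an acyclic α-acyloxy aldehyde, already carrying both esters, with a 2-bromoallyl silyl ether.
- The C4 and C6 hydroxyls are told apart through a C1/C6 acetonide; the C4 carbinol comes from a 1,3-anti (Evans–Saksena) reduction of a β-hydroxy vinyl ketone.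
- Key C–C bond: C5–C6, by an Evans syn-aldol of an N-isovaleryl oxazolidinone with silyl-protected glycolaldehyde, which sets C5 and C6.
- The side-chain acid is made from the same aldehyde by an E-selective Wittig reaction.

Assumption and numbering used below: ring atoms are C1 (C=O), C2 (C–CH2OH), C3 (=CH), C4 (CH–O-isobutyryl), C5 (CH–iPr), C6 (CH–O-enoyl); the target is (4S,5S,6R) in this numbering with an E side chain. The route has not been run; conditions are standard literature ones.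

**Step 1**
Reactants: 1 (R)-4-benzyl-1,3-oxazolidin-2-one; 2 3-methylbutanoyl chloride
Product: 3 (4R)-4-benzyl-3-(3-methylbutanoyl)-1,3-oxazolidin-2-one
Conditions: Et3N, DMAP (cat.), CH2Cl2, 0 °C → rt
Reagents that add atoms: none
Why: DMAP-catalysed N-acylation attaches the Evans auxiliary to the isovaleryl unit; no stereocentre is formed.

**Step 2**
Reactants: 3 (4R)-4-benzyl-3-(3-methylbutanoyl)-1,3-oxazolidin-2-one; 4 2-[(tert-butyldimethylsilyl)oxy]acetaldehyde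
Product: 6 (4R)-4-benzyl-3-[(2R,3R)-4-[(tert-butyldimethylsilyl)oxy]-3-hydroxy-2-(propan-2-yl)butanoyl]-1,3-oxazolidin-2-one, via Z-boron enolate 5 (not isolated)
Conditions: n-Bu2BOTf, i-Pr2NEt, CH2Cl2, 0 °C; then 4, −78 → 0 °C; pH 7 buffer, MeOH, 30% H2O2
Reagents that add atoms: none
Why: Evans syn-aldol: the Z-boron enolate reacts through a Zimmerman–Traxler chair on the face away from the benzyl group, so the (R)-auxiliary sets both new centres (2R,3R; ring C5 and C6) syn while forming the C5–C6 bond.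

**Step 3**
Reactants: 6 the aldol adduct
Product: 7 (2R,3R)-4-[(tert-butyldimethylsilyl)oxy]-3-hydroxy-N-methoxy-N-methyl-2-(propan-2-yl)butanamide
Conditions: MeNHOMe·HCl, AlMe3, CH2Cl2, −15 → 0 °C
Reagents that add atoms: N,O-dimethylhydroxylamine hydrochloride, CNOC.Cl
Why: Aluminium-amide transamination, directed by the free β-alkoxide to the exocyclic carbonyl, gives the Weinreb amide without touching C5 or C6 and returns the auxiliary.

**Step 4**
Reactants: 7 the Weinreb amide; 8 vinylmagnesium bromide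
Product: 9 (4R,5R)-6-[(tert-butyldimethylsilyl)oxy]-5-hydroxy-4-(propan-2-yl)hex-1-en-3-one
Conditions: 8 (3.5 equiv), THF, −78 → 0 °C; inverse quench into cold aq. NH4Cl; used crude
Reagents that add atoms: none
Why: Weinreb ketone synthesis: the chelated tetrahedral intermediate stops at mono-addition, one equivalent of Grignard reagent being consumed by the free hydroxyl.

**Step 5**
Reactants: 9 the β-hydroxy vinyl ketone
Product: 10 (3S,4S,5R)-6-[(tert-butyldimethylsilyl)oxy]-4-(propan-2-yl)hex-1-ene-3,5-diol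
Conditions: Me4NBH(OAc)3, MeCN/AcOH (1:1), −30 °C
Reagents that add atoms: none
Why: Evans–Saksena reduction: boron binds the C6 hydroxyl and delivers hydride intramolecularly through a chair transition state, giving the 1,3-anti diol and thus the (3S) carbinol (ring C4).

**Step 6**
Reactants: 10 the anti-diol silyl ether
Product: 11 (2R,3S,4S)-3-(propan-2-yl)hex-5-ene-1,2,4-triol
Conditions: HF·pyridine, pyridine, THF, 0 °C → rt
Reagents that add atoms: none
Why: Fluoride cleavage of the primary silyl ether (Si–F bond formation) exposes the 1,2-diol needed to differentiate the two secondary hydroxyls.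

**Step 7**
Reactants: 11 the triol
Product: 12 (3S,4S)-4-[(4R)-2,2-dimethyl-1,3-dioxolan-4-yl]-5-methylhex-1-en-3-ol
Conditions: Me2C(OMe)2, PPTS (cat.), CH2Cl2, rt
Reagents that add atoms: 2,2-dimethoxypropane, COC(C)(C)OC
Why: Thermodynamic acetonide formation takes the terminal 1,2-diol as a dioxolane in preference to the anti-1,3-diol (whose dioxane would be a twist-boat), leaving only the C4 hydroxyl free.

**Step 8**
Reactants: 12 the acetonide alcohol; 13 2-methylpropanoyl chloride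
Product: 14 (3S,4S)-4-[(4R)-2,2-dimethyl-1,3-dioxolan-4-yl]-5-methylhex-1-en-3-yl 2-methylpropanoate
Conditions: pyridine, DMAP (cat.), CH2Cl2, 0 °C → rt
Reagents that add atoms: none
Why: DMAP-catalysed acylation of the only free hydroxyl installs the C4 isobutyrate with retention.

**Step 9**
Reactants: 14 the acetonide ester
Product: 15 (3S,4R,5R)-5,6-dihydroxy-4-(propan-2-yl)hex-1-en-3-yl 2-methylpropanoate
Conditions: AcOH/H2O (4:1), 40 °C
Reagents that add atoms: none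
Why: Mild acid-catalysed acetal hydrolysis frees the 1,2-diol while the hindered allylic isobutyrate survives.

**Step 10**
Reactants: 15 the diol ester
Product: 16 (3S,4R,5R)-5-hydroxy-4-(propan-2-yl)-6-[(triethylsilyl)oxy]hex-1-en-3-yl 2-methylpropanoate
Conditions: TESCl (1.05 equiv), imidazole, CH2Cl2, −78 → −20 °C
Reagents that add atoms: chlorotriethylsilane, CC[Si](Cl)(CC)CC
Why: Kinetically selective silylation of the primary over the hindered secondary hydroxyl.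

**Step 11**
Reactants: 4 2-[(tert-butyldimethylsilyl)oxy]acetaldehyde; 17 ethyl 2-(triphenyl-λ5-phosphanylidene)propanoate
Product: 18 ethyl (2E)-4-[(tert-butyldimethylsilyl)oxy]-2-methylbut-2-enoate
Conditions: CH2Cl2, rt
Reagents that add atoms: none
Why: Wittig olefination with a stabilised ylide gives the (E)-trisubstituted enoate.

**Step 12**
Reactants: 18 the ethyl ester
Product: 19 (2E)-4-[(tert-butyldimethylsilyl)oxy]-2-methylbut-2-enoic acid
Conditions: LiOH, THF/MeOH/H2O, rt; then cold 1 M HCl to pH 4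
Reagents that add atoms: lithium hydroxide, [Li+].[OH-]
Why: Saponification of the ethyl ester; the allylic silyl ether and the E-alkene are stable to aqueous LiOH at room temperature.

**Step 13**
Reactants: 16 the C6 alcohol; 19 the side-chain acid
Product: 21 (2R,3S,4S)-4-[(2-methylpropanoyl)oxy]-3-(propan-2-yl)-1-[(triethylsilyl)oxy]hex-5-en-2-yl (2E)-4-[(tert-butyldimethylsilyl)oxy]-2-methylbut-2-enoate, via mixed anhydride 20 (not isolated)
Conditions: 19, 2,4,6-trichlorobenzoyl chloride, Et3N, THF, rt; then 16, DMAP, toluene, rt → 40 °C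
Reagents that add atoms: none
Why: Yamaguchi esterification: DMAP attacks the less hindered enoyl carbonyl of the mixed anhydride and the acylpyridinium esterifies the hindered C6 hydroxyl with retention at C6 and at the alkene.

**Step 14**
Reactants: 21 the diester TES ether
Product: 22 (2R,3S,4S)-1-hydroxy-4-[(2-methylpropanoyl)oxy]-3-(propan-2-yl)hex-5-en-2-yl (2E)-4-[(tert-butyldimethylsilyl)oxy]-2-methylbut-2-enoate
Conditions: PPTS (cat.), MeOH/CH2Cl2, 0 °C; used at once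
Reagents that add atoms: none
Why: Acid-catalysed methanolysis removes the primary triethylsilyl ether a few hundred times faster than the primary TBS ether.

**Step 15**
Reactants: 22 the primary alcohol
Product: 23 (2R,3S,4S)-4-[(2-methylpropanoyl)oxy]-1-oxo-3-(propan-2-yl)hex-5-en-2-yl (2E)-4-[(tert-butyldimethylsilyl)oxy]-2-methylbut-2-enoate
Conditions: Dess–Martin periodinane, pyridine, CH2Cl2, 0 °C → rt
Reagents that add atoms: none
Why: Dess–Martin oxidation gives the α-acyloxy aldehyde under non-basic conditions that do not epimerise C6.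

**Step 16**
Reactants: 24 2-bromoprop-2-en-1-ol
Product: 25 [(2-bromoprop-2-en-1-yl)oxy](tert-butyl)dimethylsilane
Conditions: TBSCl, imidazole, CH2Cl2, rt
Reagents that add atoms: tert-butyl(chloro)dimethylsilane, CC(C)(C)[Si](C)(C)Cl
Why: Standard imidazole-promoted silylation of the primary allylic alcohol.

**Step 17**
Reactants: 23 the aldehyde; 25 the 2-bromoallyl silyl ether
Product: 26 (3S,4S,5R,6RS)-7-{[(tert-butyldimethylsilyl)oxy]methyl}-6-hydroxy-3-[(2-methylpropanoyl)oxy]-4-(propan-2-yl)octa-1,7-dien-5-yl (2E)-4-[(tert-butyldimethylsilyl)oxy]-2-methylbut-2-enoate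
Conditions: CrCl2 (5 equiv), NiCl2 (2 mol%), DMF, rt
Reagents that add atoms: none
Why: Nozaki–Hiyama–Kishi coupling: the nickel-generated alkenylchromium(III) species adds only to the aldehyde and tolerates both esters; the new carbinol (ring C1) forms as an epimer mixture that the later oxidation removes.

**Step 18**
Reactants: 26 the diene
Product: 27 (1R,2RS,5S,6S)-3-{[(tert-butyldimethylsilyl)oxy]methyl}-2-hydroxy-5-[(2-methylpropanoyl)oxy]-6-(propan-2-yl)cyclohex-3-en-1-yl (2E)-4-[(tert-butyldimethylsilyl)oxy]-2-methylbut-2-enoate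
Conditions: Grubbs II (5 mol%), CH2Cl2 (5 mM), 40 °C
Reagents that add atoms: none
Why: Ring-closing metathesis, initiating at the monosubstituted vinyl group, forms the six-membered ring at C2=C3 and releases ethene.

**Step 19**
Reactants: 27 the cyclohexenol
Product: 28 (1R,5S,6S)-3-{[(tert-butyldimethylsilyl)oxy]methyl}-5-[(2-methylpropanoyl)oxy]-2-oxo-6-(propan-2-yl)cyclohex-3-en-1-yl (2E)-4-[(tert-butyldimethylsilyl)oxy]-2-methylbut-2-enoate
Conditions: Dess–Martin periodinane, pyridine, CH2Cl2, 0 °C → rt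
Reagents that add atoms: none
Why: Dess–Martin oxidation of the allylic alcohol gives the enone and converges both C1 epimers.

**Step 20**
Reactants: 28 the bis-silyl enone
Product: 29 (1R,5S,6S)-3-(hydroxymethyl)-5-[(2-methylpropanoyl)oxy]-2-oxo-6-(propan-2-yl)cyclohex-3-en-1-yl (2E)-4-hydroxy-2-methylbut-2-enoate (target, CNP0254776.1)
Conditions: HF·pyridine, pyridine, THF, 0 °C → rt
Reagents that add atoms: none
Why: Buffered fluoride desilylation (Si–F formation) frees both primary alcohols without acyl migration, β-elimination or epimerisation of the α-acyloxy ketone.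

**Compound list**
1 | (R)-4-benzyl-1,3-oxazolidin-2-one | O=C1N[C@H](Cc2ccccc2)CO1 | starting material
2 | 3-methylbutanoyl chloride | CC(C)CC(Cl)=O | starting material
3 | (4R)-4-benzyl-3-(3-methylbutanoyl)-1,3-oxazolidin-2-one | CC(C)CC(=O)N1[C@H](Cc2ccccc2)COC1=O | intermediate
4 | 2-[(tert-butyldimethylsilyl)oxy]acetaldehyde | O=CCO[Si](C)(C)C(C)(C)C | starting material
5 | (4R)-4-benzyl-3-[(1Z)-1-[(dibutylboranyl)oxy]-3-methylbut-1-en-1-yl]-1,3-oxazolidin-2-one (Z-boron enolate) | CC(C)/C=C(\OB(CCCC)CCCC)N1[C@H](Cc2ccccc2)COC1=O | intermediate (not isolated)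
6 | (4R)-4-benzyl-3-[(2R,3R)-4-[(tert-butyldimethylsilyl)oxy]-3-hydroxy-2-(propan-2-yl)butanoyl]-1,3-oxazolidin-2-one | O=C([C@H](C(C)C)[C@@H](O)CO[Si](C)(C)C(C)(C)C)N1[C@H](Cc2ccccc2)COC1=O | intermediate
7 | (2R,3R)-4-[(tert-butyldimethylsilyl)oxy]-3-hydroxy-N-methoxy-N-methyl-2-(propan-2-yl)butanamide | CON(C)C(=O)[C@H](C(C)C)[C@@H](O)CO[Si](C)(C)C(C)(C)C | intermediate
8 | vinylmagnesium bromide | C=C[Mg]Br | starting material
9 | (4R,5R)-6-[(tert-butyldimethylsilyl)oxy]-5-hydroxy-4-(propan-2-yl)hex-1-en-3-one | C=CC(=O)[C@H](C(C)C)[C@@H](O)CO[Si](C)(C)C(C)(C)C | intermediate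
10 | (3S,4S,5R)-6-[(tert-butyldimethylsilyl)oxy]-4-(propan-2-yl)hex-1-ene-3,5-diol | C=C[C@H](O)[C@H](C(C)C)[C@@H](O)CO[Si](C)(C)C(C)(C)C | intermediate
11 | (2R,3S,4S)-3-(propan-2-yl)hex-5-ene-1,2,4-triol | C=C[C@H](O)[C@H](C(C)C)[C@@H](O)CO | intermediate
12 | (3S,4S)-4-[(4R)-2,2-dimethyl-1,3-dioxolan-4-yl]-5-methylhex-1-en-3-ol | C=C[C@H](O)[C@H](C(C)C)[C@@H]1COC(C)(C)O1 | intermediate
13 | 2-methylpropanoyl chloride | CC(C)C(Cl)=O | starting material
14 | (3S,4S)-4-[(4R)-2,2-dimethyl-1,3-dioxolan-4-yl]-5-methylhex-1-en-3-yl 2-methylpropanoate | C=C[C@H](OC(=O)C(C)C)[C@H](C(C)C)[C@@H]1COC(C)(C)O1 | intermediate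
15 | (3S,4R,5R)-5,6-dihydroxy-4-(propan-2-yl)hex-1-en-3-yl 2-methylpropanoate | C=C[C@H](OC(=O)C(C)C)[C@H](C(C)C)[C@@H](O)CO | intermediate
16 | (3S,4R,5R)-5-hydroxy-4-(propan-2-yl)-6-[(triethylsilyl)oxy]hex-1-en-3-yl 2-methylpropanoate | C=C[C@H](OC(=O)C(C)C)[C@H](C(C)C)[C@@H](O)CO[Si](CC)(CC)CC | intermediate
17 | ethyl 2-(triphenyl-λ5-phosphanylidene)propanoate | CCOC(=O)C(C)=P(c1ccccc1)(c1ccccc1)c1ccccc1 | starting material
18 | ethyl (2E)-4-[(tert-butyldimethylsilyl)oxy]-2-methylbut-2-enoate | CCOC(=O)/C(C)=C/CO[Si](C)(C)C(C)(C)C | intermediate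
19 | (2E)-4-[(tert-butyldimethylsilyl)oxy]-2-methylbut-2-enoic acid | OC(=O)/C(C)=C/CO[Si](C)(C)C(C)(C)C | intermediate
20 | (2E)-4-[(tert-butyldimethylsilyl)oxy]-2-methylbut-2-enoic 2,4,6-trichlorobenzoic anhydride | O=C(OC(=O)/C(C)=C/CO[Si](C)(C)C(C)(C)C)c1c(Cl)cc(Cl)cc1Cl | intermediate (not isolated)
21 | (2R,3S,4S)-4-[(2-methylpropanoyl)oxy]-3-(propan-2-yl)-1-[(triethylsilyl)oxy]hex-5-en-2-yl (2E)-4-[(tert-butyldimethylsilyl)oxy]-2-methylbut-2-enoate | C=C[C@H](OC(=O)C(C)C)[C@H](C(C)C)[C@@H](OC(=O)/C(C)=C/CO[Si](C)(C)C(C)(C)C)CO[Si](CC)(CC)CC | intermediate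
22 | (2R,3S,4S)-1-hydroxy-4-[(2-methylpropanoyl)oxy]-3-(propan-2-yl)hex-5-en-2-yl (2E)-4-[(tert-butyldimethylsilyl)oxy]-2-methylbut-2-enoate | C=C[C@H](OC(=O)C(C)C)[C@H](C(C)C)[C@@H](OC(=O)/C(C)=C/CO[Si](C)(C)C(C)(C)C)CO | intermediate
23 | (2R,3S,4S)-4-[(2-methylpropanoyl)oxy]-1-oxo-3-(propan-2-yl)hex-5-en-2-yl (2E)-4-[(tert-butyldimethylsilyl)oxy]-2-methylbut-2-enoate | C=C[C@H](OC(=O)C(C)C)[C@H](C(C)C)[C@@H](OC(=O)/C(C)=C/CO[Si](C)(C)C(C)(C)C)C=O | intermediate
24 | 2-bromoprop-2-en-1-ol | C=C(Br)CO | starting material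
25 | [(2-bromoprop-2-en-1-yl)oxy](tert-butyl)dimethylsilane | C=C(Br)CO[Si](C)(C)C(C)(C)C | intermediate
26 | (3S,4S,5R,6RS)-7-{[(tert-butyldimethylsilyl)oxy]methyl}-6-hydroxy-3-[(2-methylpropanoyl)oxy]-4-(propan-2-yl)octa-1,7-dien-5-yl (2E)-4-[(tert-butyldimethylsilyl)oxy]-2-methylbut-2-enoate (both carbinol epimers) | C=C[C@H](OC(=O)C(C)C)[C@H](C(C)C)[C@@H](OC(=O)/C(C)=C/CO[Si](C)(C)C(C)(C)C)C(O)C(=C)CO[Si](C)(C)C(C)(C)C | intermediate
27 | (1R,2RS,5S,6S)-3-{[(tert-butyldimethylsilyl)oxy]methyl}-2-hydroxy-5-[(2-methylpropanoyl)oxy]-6-(propan-2-yl)cyclohex-3-en-1-yl (2E)-4-[(tert-butyldimethylsilyl)oxy]-2-methylbut-2-enoate | C/C(=C\CO[Si](C)(C)C(C)(C)C)C(=O)O[C@H]1C(O)C(CO[Si](C)(C)C(C)(C)C)=C[C@H](OC(=O)C(C)C)[C@@H]1C(C)C | intermediate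
28 | (1R,5S,6S)-3-{[(tert-butyldimethylsilyl)oxy]methyl}-5-[(2-methylpropanoyl)oxy]-2-oxo-6-(propan-2-yl)cyclohex-3-en-1-yl (2E)-4-[(tert-butyldimethylsilyl)oxy]-2-methylbut-2-enoate | C/C(=C\CO[Si](C)(C)C(C)(C)C)C(=O)O[C@H]1C(=O)C(CO[Si](C)(C)C(C)(C)C)=C[C@H](OC(=O)C(C)C)[C@@H]1C(C)C | intermediate
29 | (1R,5S,6S)-3-(hydroxymethyl)-5-[(2-methylpropanoyl)oxy]-2-oxo-6-(propan-2-yl)cyclohex-3-en-1-yl (2E)-4-hydroxy-2-methylbut-2-enoate | C/C(=C\CO)C(=O)O[C@H]1C(=O)C(CO)=C[C@H](OC(=O)C(C)C)[C@@H]1C(C)C | target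

**Totals**
Total step count: 20. Longest linear sequence: 17 steps (steps 1–10, 13–15, 17–20); steps 11–12 and 16 make the side-chain acid and the bromide.

**Three steps most likely to fail, with fallbacks**

Step 4. The β-hydroxy vinyl ketone 9 is prone to aza-Michael addition of the liberated MeNHOMe, oxa-Michael closure and dehydration. The fallback masks the vinyl group as a silyl alkyne. It sets out from 7: lithium (trimethylsilyl)acetylide (TMS-acetylene, n-BuLi, THF, −78 → 0 °C) gives the ynone (4R,5R)-6-[(tert-butyldimethylsilyl)oxy]-5-hydroxy-4-(propan-2-yl)-1-(trimethylsilyl)hex-1-yn-3-one F1. The same Me4NBH(OAc)3 anti-reduction gives (3R,4S,5R)-6-[(tert-butyldimethylsilyl)oxy]-4-(propan-2-yl)-1-(trimethylsilyl)hex-1-yne-3,5-diol F2. K2CO3 in MeOH removes the C-silyl group to give (3R,4S,5R)-6-[(tert-butyldimethylsilyl)oxy]-4-(propan-2-yl)hex-1-yne-3,5-diol F3. Lindlar semihydrogenation (H2, Pd/CaCO3/Pb, quinoline, EtOAc) then returns to the route at 10.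

Step 17. The hindered 2-bromoalkene may insert slowly and the α-acyloxy aldehyde may not survive long exposure to chromium salts. The fallback forms the C1–C2 bond by a Morita–Baylis–Hillman reaction. It sets out from 23: acrolein and DABCO (THF, 0 °C) give the enal (3S,4S,5R,6RS)-7-formyl-6-hydroxy-3-[(2-methylpropanoyl)oxy]-4-(propan-2-yl)octa-1,7-dien-5-yl (2E)-4-[(tert-butyldimethylsilyl)oxy]-2-methylbut-2-enoate F4. Luche reduction (NaBH4, CeCl3·7H2O, MeOH, −78 °C) gives the allylic diol (3S,4S,5R,6RS)-6-hydroxy-7-(hydroxymethyl)-3-[(2-methylpropanoyl)oxy]-4-(propan-2-yl)octa-1,7-dien-5-yl (2E)-4-[(tert-butyldimethylsilyl)oxy]-2-methylbut-2-enoate F5. Selective silylation of its primary hydroxyl (TBSCl, imidazole, CH2Cl2, −20 °C) returns to the route at 26.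

Step 18. The 1,1-disubstituted alkene flanked by two oxygenated carbons may not cyclise. The fallback closes the ring on an unsubstituted diene and adds C7 afterwards. It sets out from 23: vinylmagnesium bromide 8 (THF, −78 °C) adds to the aldehyde only and gives (3S,4S,5R,6RS)-6-hydroxy-3-[(2-methylpropanoyl)oxy]-4-(propan-2-yl)octa-1,7-dien-5-yl (2E)-4-[(tert-butyldimethylsilyl)oxy]-2-methylbut-2-enoate F6. Grubbs II closes the ring between two monosubstituted alkenes to (1R,2RS,5S,6S)-2-hydroxy-5-[(2-methylpropanoyl)oxy]-6-(propan-2-yl)cyclohex-3-en-1-yl (2E)-4-[(tert-butyldimethylsilyl)oxy]-2-methylbut-2-enoate F7. Dess–Martin oxidation gives (1R,5S,6S)-5-[(2-methylpropanoyl)oxy]-2-oxo-6-(propan-2-yl)cyclohex-3-en-1-yl (2E)-4-[(tert-butyldimethylsilyl)oxy]-2-methylbut-2-enoate F8. Morita–Baylis–Hillman hydroxymethylation (aq. HCHO, DMAP, THF/H2O, rt) gives (1R,5S,6S)-3-(hydroxymethyl)-5-[(2-methylpropanoyl)oxy]-2-oxo-6-(propan-2-yl)cyclohex-3-en-1-yl (2E)-4-[(tert-butyldimethylsilyl)oxy]-2-methylbut-2-enoate F9. HF·pyridine as in step 20 then returns to the route at 29.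

**Further compounds**
F1 | step 4 | (4R,5R)-6-[(tert-butyldimethylsilyl)oxy]-5-hydroxy-4-(propan-2-yl)-1-(trimethylsilyl)hex-1-yn-3-one | C[Si](C)(C)C#CC(=O)[C@H](C(C)C)[C@@H](O)CO[Si](C)(C)C(C)(C)C
F2 | step 4 | (3R,4S,5R)-6-[(tert-butyldimethylsilyl)oxy]-4-(propan-2-yl)-1-(trimethylsilyl)hex-1-yne-3,5-diol | C[Si](C)(C)C#C[C@H](O)[C@H](C(C)C)[C@@H](O)CO[Si](C)(C)C(C)(C)C
F3 | step 4 | (3R,4S,5R)-6-[(tert-butyldimethylsilyl)oxy]-4-(propan-2-yl)hex-1-yne-3,5-diol | C#C[C@H](O)[C@H](C(C)C)[C@@H](O)CO[Si](C)(C)C(C)(C)C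
F4 | step 17 | (3S,4S,5R,6RS)-7-formyl-6-hydroxy-3-[(2-methylpropanoyl)oxy]-4-(propan-2-yl)octa-1,7-dien-5-yl (2E)-4-[(tert-butyldimethylsilyl)oxy]-2-methylbut-2-enoate | C=C[C@H](OC(=O)C(C)C)[C@H](C(C)C)[C@@H](OC(=O)/C(C)=C/CO[Si](C)(C)C(C)(C)C)C(O)C(=C)C=O
F5 | step 17 | (3S,4S,5R,6RS)-6-hydroxy-7-(hydroxymethyl)-3-[(2-methylpropanoyl)oxy]-4-(propan-2-yl)octa-1,7-dien-5-yl (2E)-4-[(tert-butyldimethylsilyl)oxy]-2-methylbut-2-enoate | C=C[C@H](OC(=O)C(C)C)[C@H](C(C)C)[C@@H](OC(=O)/C(C)=C/CO[Si](C)(C)C(C)(C)C)C(O)C(=C)CO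
F6 | step 18 | (3S,4S,5R,6RS)-6-hydroxy-3-[(2-methylpropanoyl)oxy]-4-(propan-2-yl)octa-1,7-dien-5-yl (2E)-4-[(tert-butyldimethylsilyl)oxy]-2-methylbut-2-enoate | C=C[C@H](OC(=O)C(C)C)[C@H](C(C)C)[C@@H](OC(=O)/C(C)=C/CO[Si](C)(C)C(C)(C)C)C(O)C=C
F7 | step 18 | (1R,2RS,5S,6S)-2-hydroxy-5-[(2-methylpropanoyl)oxy]-6-(propan-2-yl)cyclohex-3-en-1-yl (2E)-4-[(tert-butyldimethylsilyl)oxy]-2-methylbut-2-enoate | C/C(=C\CO[Si](C)(C)C(C)(C)C)C(=O)O[C@H]1C(O)C=C[C@H](OC(=O)C(C)C)[C@@H]1C(C)C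
F8 | step 18 | (1R,5S,6S)-5-[(2-methylpropanoyl)oxy]-2-oxo-6-(propan-2-yl)cyclohex-3-en-1-yl (2E)-4-[(tert-butyldimethylsilyl)oxy]-2-methylbut-2-enoate | C/C(=C\CO[Si](C)(C)C(C)(C)C)C(=O)O[C@H]1C(=O)C=C[C@H](OC(=O)C(C)C)[C@@H]1C(C)C
F9 | step 18 | (1R,5S,6S)-3-(hydroxymethyl)-5-[(2-methylpropanoyl)oxy]-2-oxo-6-(propan-2-yl)cyclohex-3-en-1-yl (2E)-4-[(tert-butyldimethylsilyl)oxy]-2-methylbut-2-enoate | C/C(=C\CO[Si](C)(C)C(C)(C)C)C(=O)O[C@H]1C(=O)C(CO)=C[C@H](OC(=O)C(C)C)[C@@H]1C(C)C
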